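## The problem

The target 20 is an achiral macrocyclic bis(bibenzyl): four benzene rings in a 17-membered ring, joined alternately by two diaryl ether oxygens and two CH2CH2 bridges. Ring A (alkyl at C1, aryloxy at C3, hydroxyls at C4 and C5) is bonded through its C3 oxygen to the para-phenylene ring B. Ring B is tied by an ethylene bridge to ring C (alkyl at C1, aryloxy at C2, hydroxyls at C3 and C4). The C2 oxygen of ring C carries ring D, whose ortho carbon starts the second ethylene bridge back to C1 of ring A.

There is no stereocentre, so nothing has to be controlled in space; the difficulty is connectivity. The ring C–O–ring D ether is flanked on ring C by the bridge carbon and by an oxygen substituent, and on ring D by the other bridge, so it is the most hindered bond of the molecule. On ring A one of three adjacent oxygens must be told apart from the other two. The two catechols are sensitive to air and base and should be unveiled in the last step. An aryl halide kept for the ring-closing etherification excludes palladium-catalysed hydrogenation for every reduction along the way.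

The feature that opens the plan is ring D: it carries only two substituents, on adjacent carbons, namely the ring C oxygen and the benzylic carbon of the bridge to ring A. That is the pattern left when a nucleophile and an electrophile add across benzyne.

## Retrosynthesis

**Catechol release.** The four O–CH3 bonds of macrocycle 19 are cut last, so 20 comes from its tetramethyl ether. Methyl ethers are the only groups that survive every earlier step and still leave with BBr3 without harming diaryl ethers. The forward reaction only has to be clean on a compound with no other functionality.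

**Ring closure at the ring A oxygen.** The bond between the C3 oxygen of ring A and the para carbon of ring B is cut, leading to bromophenol 18. Of the two ether bonds this is the unhindered one (a guaiacol-type phenol and a para-alkyl aryl bromide), so it is the better place for a macrocyclic Ullmann coupling. Closing at an ethylene bridge would require extra handles on two rings. The precursor is acyclic and is asked only to cyclise under high dilution.

**Bridge adjustment.** The free phenol of 18 is traced to benzyl ether 17, the CH2CH2 bridge of 17 to ketone 16, and 16 to the α-hydroxy ketone 15. No skeletal bond is cut; the bridge oxygens are the price of forming the bridge by carbonyl addition. They are removed in two chemoselective reductions (SmI2, then Et3SiH/CF3CO2H) that leave the aryl bromide alone.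

**Three-component union at ring D.** Both bonds to ring D are cut at once: the ring C oxygen–ring D carbon bond and the ring D carbon–carbinol carbon bond. This leads to phenol 4, the ortho-silylaryl triflate 11 as benzyne source, and arylglyoxal 10. Against a stepwise ether synthesis followed by olefination, this cut uses the strain of benzyne 13 to overcome the hindrance around the ring C oxygen. It also joins three fragments of similar size in one flask. The forward reaction must capture the aryl anion at the aldehyde carbon faster than it is protonated.

**Ring C/ring B fragment.** The ethylene bridge of 4 is cut at the olefin of stilbene 3, which comes from salicylaldehyde 1 and phosphonium salt 2 by a Wittig reaction. Both are catalogue compounds, and the ring C oxygen pattern is bought. The alkene is saturated with diimide, which spares the bromide.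

**Ring A fragment.** Glyoxal 10 comes from methyl ketone 8 by oxidation of the methyl group. Ketone 8 comes from carbinol 7 and aldehyde 6 by methyl addition and oxidation, and 6 from commercial 3-hydroxy-4,5-dimethoxybenzaldehyde 5 by benzylation. The benzyl group marks the one ring A oxygen that later becomes the macrocyclic ether; the other two stay as methyl ethers.

## Roads not taken

**Alternative 1:** The macrocycle is cut at the bond between ring B and the CH2 of the ring C/ring B bridge. The seco compound A2 carries a vinyl group on ring C and the ring B bromide already attached to ring A through the ether. Hydroboration of the styrene with a dialkylborane and intramolecular B-alkyl Suzuki–Miyaura coupling (Pd(dppf)Cl2) would give A1, which is the same compound as 19.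
- Merits: sp3–sp2 macrocyclisations of this kind are dependable at high dilution, and the ring A–O–ring B ether can be made early and intermolecularly, where Ullmann chemistry works best.
- Weak points: A2 still contains the hindered ring C–O–ring D ether and the ortho bridge of ring D, so the hardest bond of the molecule is only postponed. A vinyl group next to that ether must also be carried or introduced late.
- Comparison: for the ring closure itself this road is probably safer than the Ullmann cyclisation of 18. The chosen plan sets against it the one-flask union that makes the hindered ether and the bridge together, and a shorter sequence. If step 11 fails, this closure is the natural redesign.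

**Alternative 2:** Ring A is built rather than bought. Photochemical Wolff rearrangement of the unsaturated diazo ketone A4 would give a vinylketene that adds to di-tert-butoxyethyne A5. Ring opening of the cyclobutenone and six-electron closure (Danheiser benzannulation) would give phenol A3 with three new C–C bonds.
- Merits: the oxygen that must become the macrocyclic ether emerges as the only free phenol, so no protecting-group step is spent on ring A, and the tert-butyl ethers leave with mild acid.
- Weak points: A5 is thermally fragile and must be prepared. A4 needs the whole ring D/ring C/ring B assembly, including the hindered ether, before the annulation. The benzene ring that is built is available in catalogues with the correct oxygen pattern.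
- Comparison: the differentiation of the ring A oxygens is more elegant than the benzyl group used here, which costs two steps (3 and 10). The chosen plan accepts that cost because it puts its effort into the ring D bonds, which this alternative leaves unsolved.

**Alternative 3:** The ring A–CH2 bond is formed by a para-Claisen sequence. The macrocyclic 2-arylallyl ether A7, attached at the central ring A oxygen, would on heating undergo a [3,3] shift to a blocked ortho carbon and then a Cope shift to the para carbon, giving A6.
- Merits: no metal, no halide to protect through reductions, and the C–C bond is made at the correct ring A carbon by the symmetry of the rearrangement.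
- Weak points: both sigmatropic shifts must take place inside a 17-membered ring, where the chair transition states are constrained by the other three rings. A6 carries an exocyclic methylene on the bridge, one carbon too many, which must be cleaved and the resulting ketone deoxygenated. A7 itself needs a macrocyclisation and the hindered ring C–O–ring D ether.
- Comparison: the corrective steps after the key event are similar in number (two reductions here, cleavage and deoxygenation there). The chosen plan performs its key step on acyclic fragments without conformational demands and closes the ring by a reaction type established for macrocyclic diaryl ethers.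

Key step: step 7

Assumption: alkene 3 is handled as an E/Z mixture because both isomers converge on 4 in step 2, so its SMILES carries no alkene geometry. The target has no stereocentre.

## Route

Step 1
Reactants: 1 2-hydroxy-3,4-dimethoxybenzaldehyde; 2 (4-bromobenzyl)triphenylphosphonium bromide
Product: 3 6-[2-(4-bromophenyl)ethenyl]-2,3-dimethoxyphenol (E/Z mixture)
Conditions: KOtBu (2.3 equiv), THF, 0 °C → rt
Reagents that add atoms: none
Why: Wittig olefination with a semi-stabilised ylide; the extra equivalent of base converts the phenol into its phenoxide, which salicylaldehydes tolerate in this reaction, and the alkene geometry is irrelevant because the double bond is saturated next.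

Step 2
Reactants: 3 6-[2-(4-bromophenyl)ethenyl]-2,3-dimethoxyphenol
Product: 4 6-[2-(4-bromophenyl)ethyl]-2,3-dimethoxyphenol
Conditions: TsNHNH2, NaOAc, THF/H2O, reflux
Reagents that add atoms: none
Why: Diimide generated from the sulfonyl hydrazide transfers two hydrogens to the stilbene in a concerted syn addition and leaves the aryl bromide untouched, which catalytic hydrogenation over palladium would not.

Step 3
Reactants: 5 3-hydroxy-4,5-dimethoxybenzaldehyde
Product: 6 3-(benzyloxy)-4,5-dimethoxybenzaldehyde
Conditions: BnBr, K2CO3, DMF, 60 °C
Reagents that add atoms: benzyl bromide, BrCc1ccccc1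
Why: Williamson etherification of the only free phenol; benzyl is stable to Grignard reagent, oxidants, fluoride, SmI2 and brief acid, and can later be removed without touching methyl ethers.

Step 4
Reactants: 6 3-(benzyloxy)-4,5-dimethoxybenzaldehyde
Product: 7 1-[3-(benzyloxy)-4,5-dimethoxyphenyl]ethanol (racemic)
Conditions: MeMgBr, THF, 0 °C; aq. NH4Cl
Reagents that add atoms: methylmagnesium bromide, C[Mg]Br
Why: Grignard addition to an aromatic aldehyde; the carbinol is formed racemic and its configuration disappears in the next step.

Step 5
Reactants: 7 1-[3-(benzyloxy)-4,5-dimethoxyphenyl]ethanol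
Product: 8 1-[3-(benzyloxy)-4,5-dimethoxyphenyl]ethanone
Conditions: MnO2 (activated, excess), CH2Cl2, rt
Reagents that add atoms: none
Why: Selective oxidation of a benzylic secondary alcohol to the aryl methyl ketone under neutral conditions.

Step 6
Reactants: 8 1-[3-(benzyloxy)-4,5-dimethoxyphenyl]ethanone
Product: 10 2-[3-(benzyloxy)-4,5-dimethoxyphenyl]-2-oxoacetaldehyde, via glyoxal hydrate 9 (not isolated)
Conditions: SeO2, 1,4-dioxane/H2O, reflux; filter; then toluene, Dean–Stark, use at once
Reagents that add atoms: selenium dioxide, O=[Se]=O
Why: Riley oxidation of the enolisable methyl group of an acetophenone gives the arylglyoxal, first as its hydrate; azeotropic removal of water delivers the anhydrous aldehyde needed for the next step.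

Step 7
Reactants: 4 6-[2-(4-bromophenyl)ethyl]-2,3-dimethoxyphenol; 11 2-(trimethylsilyl)phenyl trifluoromethanesulfonate; 10 2-[3-(benzyloxy)-4,5-dimethoxyphenyl]-2-oxoacetaldehyde
Product: 15 1-[3-(benzyloxy)-4,5-dimethoxyphenyl]-2-(2-{6-[2-(4-bromophenyl)ethyl]-2,3-dimethoxyphenoxy}phenyl)-2-hydroxyethanone (racemic), via potassium phenoxide 12 (not isolated), via benzyne 13 (not isolated), via aryl anion 14 (not isolated)
Conditions: 4, KH (1.0 equiv), THF, 0 °C; 18-crown-6, 10 (3 equiv); then KF and 11 (1.3 equiv, slow addition), THF, 0 °C → rt; aq. NH4Cl
Reagents that add atoms: none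
Why: Proposed new method: fluoride attacks silicon of 11 and triflate leaves to give benzyne 13; the crown-ether-separated phenoxide 12 adds to the strained triple bond despite its two ortho substituents and creates aryl anion 14 on the neighbouring carbon, which is captured by the aldehyde carbon of 10 to give the alkoxide of 15. The closest known reaction type is the three-component coupling of arynes with heteroatom nucleophiles and aldehydes, together with the phenoxide–aryne–carbonyl cascade by which salicylaldehydes and arynes give xanthenols; the new element is intermolecular capture of a phenoxide-derived aryl anion by an external aldehyde. No ring is closed. The carbinol carbon is formed without control as a racemate, which is acceptable because steps 8 and 9 turn it into CH2. Regiochemistry on ring D cannot fail, since benzyne is symmetric and the two new bonds must be ortho. The aldehyde of 10 should be attacked in preference to its ketone because it is more electrophilic and less hindered, and 10 has no α-hydrogen to quench the anion; later ketol tautomerism of 15 would be harmless because both bridge carbons are reduced. Carbon capture must beat protonation: 12 is made with KH so that no phenol or conjugate acid remains, THF replaces acetonitrile, and 10 is anhydrous and in excess. Slow addition of 11 keeps benzyne from accumulating next to the product alkoxide.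

Step 8
Reactants: 15 1-[3-(benzyloxy)-4,5-dimethoxyphenyl]-2-(2-{6-[2-(4-bromophenyl)ethyl]-2,3-dimethoxyphenoxy}phenyl)-2-hydroxyethanone
Product: 16 1-[3-(benzyloxy)-4,5-dimethoxyphenyl]-2-(2-{6-[2-(4-bromophenyl)ethyl]-2,3-dimethoxyphenoxy}phenyl)ethanone
Conditions: SmI2 (2.5 equiv), THF/MeOH, −78 °C
Reagents that add atoms: none
Why: Reductive cleavage of an α-heterosubstituted ketone by divalent samarium: two single-electron transfers to the aryl ketone expel the α-hydroxyl and the samarium enolate is protonated by methanol; without HMPA at −78 °C the aryl bromide and the benzyl ether are inert.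

Step 9
Reactants: 16 1-[3-(benzyloxy)-4,5-dimethoxyphenyl]-2-(2-{6-[2-(4-bromophenyl)ethyl]-2,3-dimethoxyphenoxy}phenyl)ethanone
Product: 17 1-(benzyloxy)-5-[2-(2-{6-[2-(4-bromophenyl)ethyl]-2,3-dimethoxyphenoxy}phenyl)ethyl]-2,3-dimethoxybenzene
Conditions: Et3SiH (5 equiv), CF3CO2H/CH2Cl2, 0 °C → rt
Reagents that add atoms: none
Why: Ionic hydrogenation of an aryl ketone: protonation, hydride transfer from the silane, ionisation to the benzylic cation stabilised by ring A and a second hydride transfer give CH2; the aryl bromide and diaryl ether do not react, and any benzyl ether lost in the acid simply arrives early at 18.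

Step 10
Reactants: 17 1-(benzyloxy)-5-[2-(2-{6-[2-(4-bromophenyl)ethyl]-2,3-dimethoxyphenoxy}phenyl)ethyl]-2,3-dimethoxybenzene
Product: 18 5-[2-(2-{6-[2-(4-bromophenyl)ethyl]-2,3-dimethoxyphenoxy}phenyl)ethyl]-2,3-dimethoxyphenol
Conditions: BCl3, pentamethylbenzene, CH2Cl2, −78 °C
Reagents that add atoms: none
Why: Lewis acid debenzylation with a non-basic cation scavenger; at −78 °C the aryl benzyl ether is cleaved while aryl methyl ethers, the diaryl ether and the bromide remain, and the scavenger prevents C-benzylation of the electron-rich rings.

Step 11
Reactants: 18 5-[2-(2-{6-[2-(4-bromophenyl)ethyl]-2,3-dimethoxyphenoxy}phenyl)ethyl]-2,3-dimethoxyphenol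
Product: 19 tetra-O-methyl ether of 20 (17-membered macrocycle; ring A 4,5-dimethoxy with its C3 oxygen bonded to the para carbon of ring B; ring C 3,4-dimethoxy)
Conditions: CuI (30 mol%), N,N-dimethylglycine hydrochloride, Cs2CO3, 1,4-dioxane, 100 °C, high dilution with slow addition of 18
Reagents that add atoms: none
Why: Intramolecular Ullmann diaryl ether synthesis, a ring closure established for macrocyclic diaryl ethers; the ring is closed end-to-end between an ortho-methoxy phenoxide and an unhindered para-alkyl aryl bromide at the monovalent copper centre, and high dilution favours cyclisation over oligomerisation.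

Step 12
Reactants: 19 tetra-O-methyl ether of 20
Product: 20 target macrocycle CNP0114693.0 (ring A 4,5-dihydroxy, ring C 3,4-dihydroxy)
Conditions: BBr3 (excess), CH2Cl2, −78 °C → rt; then MeOH, H2O, degassed work-up
Reagents that add atoms: none
Why: Exhaustive Lewis acid demethylation of aryl methyl ethers; diaryl ethers and the benzylic CH2 groups are stable to BBr3, and the catechols are released only in the last operation.

## Compound list

1 | 2-hydroxy-3,4-dimethoxybenzaldehyde | COc1ccc(C=O)c(O)c1OC | starting material
2 | (4-bromobenzyl)triphenylphosphonium bromide | [Br-].Brc1ccc(C[P+](c2ccccc2)(c2ccccc2)c2ccccc2)cc1 | starting material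
3 | 6-[2-(4-bromophenyl)ethenyl]-2,3-dimethoxyphenol (E/Z mixture) | COc1ccc(C=Cc2ccc(Br)cc2)c(O)c1OC | intermediate
4 | 6-[2-(4-bromophenyl)ethyl]-2,3-dimethoxyphenol | COc1ccc(CCc2ccc(Br)cc2)c(O)c1OC | intermediate
5 | 3-hydroxy-4,5-dimethoxybenzaldehyde | COc1cc(C=O)cc(O)c1OC | starting material
6 | 3-(benzyloxy)-4,5-dimethoxybenzaldehyde | COc1cc(C=O)cc(OCc2ccccc2)c1OC | intermediate
7 | 1-[3-(benzyloxy)-4,5-dimethoxyphenyl]ethanol (racemic) | CC(O)c1cc(OC)c(OC)c(OCc2ccccc2)c1 | intermediate
8 | 1-[3-(benzyloxy)-4,5-dimethoxyphenyl]ethanone | CC(=O)c1cc(OC)c(OC)c(OCc2ccccc2)c1 | intermediate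
9 | 1-[3-(benzyloxy)-4,5-dimethoxyphenyl]-2,2-dihydroxyethanone (glyoxal hydrate, not isolated) | OC(O)C(=O)c1cc(OC)c(OC)c(OCc2ccccc2)c1 | intermediate
10 | 2-[3-(benzyloxy)-4,5-dimethoxyphenyl]-2-oxoacetaldehyde | O=CC(=O)c1cc(OC)c(OC)c(OCc2ccccc2)c1 | intermediate
11 | 2-(trimethylsilyl)phenyl trifluoromethanesulfonate | C[Si](C)(C)c1ccccc1OS(=O)(=O)C(F)(F)F | starting material
12 | potassium 6-[2-(4-bromophenyl)ethyl]-2,3-dimethoxyphenoxide (not isolated) | [K+].COc1ccc(CCc2ccc(Br)cc2)c([O-])c1OC | intermediate
13 | benzyne (1,2-didehydrobenzene, not isolated) | C1#CC=CC=C1 | intermediate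
14 | 2-{6-[2-(4-bromophenyl)ethyl]-2,3-dimethoxyphenoxy}phenylpotassium (not isolated) | COc1ccc(CCc2ccc(Br)cc2)c(Oc2ccccc2[K])c1OC | intermediate
15 | 1-[3-(benzyloxy)-4,5-dimethoxyphenyl]-2-(2-{6-[2-(4-bromophenyl)ethyl]-2,3-dimethoxyphenoxy}phenyl)-2-hydroxyethanone (racemic) | COc1ccc(CCc2ccc(Br)cc2)c(Oc2ccccc2C(O)C(=O)c2cc(OC)c(OC)c(OCc3ccccc3)c2)c1OC | intermediate
16 | 1-[3-(benzyloxy)-4,5-dimethoxyphenyl]-2-(2-{6-[2-(4-bromophenyl)ethyl]-2,3-dimethoxyphenoxy}phenyl)ethanone | COc1ccc(CCc2ccc(Br)cc2)c(Oc2ccccc2CC(=O)c2cc(OC)c(OC)c(OCc3ccccc3)c2)c1OC | intermediate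
17 | 1-(benzyloxy)-5-[2-(2-{6-[2-(4-bromophenyl)ethyl]-2,3-dimethoxyphenoxy}phenyl)ethyl]-2,3-dimethoxybenzene | COc1ccc(CCc2ccc(Br)cc2)c(Oc2ccccc2CCc2cc(OC)c(OC)c(OCc3ccccc3)c2)c1OC | intermediate
18 | 5-[2-(2-{6-[2-(4-bromophenyl)ethyl]-2,3-dimethoxyphenoxy}phenyl)ethyl]-2,3-dimethoxyphenol | COc1ccc(CCc2ccc(Br)cc2)c(Oc2ccccc2CCc2cc(OC)c(OC)c(O)c2)c1OC | intermediate
19 | tetra-O-methyl ether of the target macrocycle | COc1cc2cc(c1OC)Oc1ccc(cc1)CCc1ccc(OC)c(OC)c1Oc1ccccc1CC2 | intermediate
20 | CNP0114693.0, macrocyclic bis(bibenzyl) with ring A 4,5-diol and ring C 3,4-diol | Oc1cc2cc(c1O)Oc1ccc(cc1)CCc1ccc(O)c(O)c1Oc1ccccc1CC2 | target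

## Step count and risks

Total: 12 steps. Longest linear sequence: 10 steps (5 → 6 → 7 → 8 → 10 → 15 → 16 → 17 → 18 → 19 → 20). The ring C/ring B branch (steps 1 and 2) joins at step 7.

**Step 7 (key step, new method).** The most likely failure is protonation of the aryl anion before it reaches the aldehyde. The proton could come from residual hydrate water in 10 or from transfer of a benzylic hydrogen of the ring C side chain. Arylation of the product alkoxide by further benzyne and fluoride-induced oligomerisation of the glyoxal are secondary risks.
Fallback with known chemistry, setting out from 4 and 6 and returning at 17: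
- Nucleophilic aromatic substitution of 4 on 2-fluorobenzaldehyde (K2CO3, DMF, 120 °C) gives 2-{6-[2-(4-bromophenyl)ethyl]-2,3-dimethoxyphenoxy}benzaldehyde F1.
- Aldehyde 6 is reduced (NaBH4) to [3-(benzyloxy)-4,5-dimethoxyphenyl]methanol F2, converted with PBr3 into 1-(benzyloxy)-5-(bromomethyl)-2,3-dimethoxybenzene F3 and with PPh3 into [3-(benzyloxy)-4,5-dimethoxybenzyl]triphenylphosphonium bromide F4.
- Wittig reaction of F4 with F1 (KOtBu, THF) gives the stilbene 1-(benzyloxy)-5-[2-(2-{6-[2-(4-bromophenyl)ethyl]-2,3-dimethoxyphenoxy}phenyl)ethenyl]-2,3-dimethoxybenzene F5, and diimide reduction as in step 2 gives 17.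

**Step 11.** Oligomerisation in place of ring closure, or reductive loss of bromine during a slow coupling, is the main danger, since the transition state must fold four rings into a 17-membered loop.
Fallback from 18 returning at 19: Miyaura borylation of the aryl bromide (bis(pinacolato)diboron, Pd(dppf)Cl2, KOAc, dioxane) gives 5-{2-[2-(2,3-dimethoxy-6-{2-[4-(4,4,5,5-tetramethyl-1,3,2-dioxaborolan-2-yl)phenyl]ethyl}phenoxy)phenyl]ethyl}-2,3-dimethoxyphenol F6. It is cyclised at room temperature by oxidative Chan–Lam coupling (Cu(OAc)2, pyridine, Et3N, 4 Å sieves, air, CH2Cl2, high dilution) to 19.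

**Step 8.** The free hydroxyl is a modest leaving group, so ketyl dimerisation or over-reduction of the ketone may compete with C–O cleavage.
Fallback from 15 returning at 16: acetylation (Ac2O, pyridine, DMAP) gives 2-[3-(benzyloxy)-4,5-dimethoxyphenyl]-1-(2-{6-[2-(4-bromophenyl)ethyl]-2,3-dimethoxyphenoxy}phenyl)-2-oxoethyl acetate F7, whose α-acetoxy group is removed by zinc dust in acetic acid to give 16.

**Step 9.** Stalling at the benzylic alcohol or trifluoroacetate, or acid-induced dimerisation of a styrene formed by elimination, would lower the return.
Fallback from 16 returning at 17: Wolff–Kishner reduction in the Huang-Minlon form (N2H4·H2O, KOH, diethylene glycol, 130 → 200 °C) through the hydrazone 1-(benzyloxy)-5-[1-hydrazinylidene-2-(2-{6-[2-(4-bromophenyl)ethyl]-2,3-dimethoxyphenoxy}phenyl)ethyl]-2,3-dimethoxybenzene F8.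

**Step 6.** Over-oxidation to the arylglyoxylic acid and incomplete dehydration of the hydrate are the concerns; retained water would quench the aryl anion of step 7.
Fallback from 8 returning at 10: detrifluoroacetylative diazo transfer (LiHMDS, CF3CO2CH2CF3, then MsN3, Et3N) gives 1-[3-(benzyloxy)-4,5-dimethoxyphenyl]-2-diazoethanone F9. Oxidation with dimethyldioxirane in acetone converts it into anhydrous 10 with only volatile by-products.

## Further compounds

F1 | step 7 | 2-{6-[2-(4-bromophenyl)ethyl]-2,3-dimethoxyphenoxy}benzaldehyde | COc1ccc(CCc2ccc(Br)cc2)c(Oc2ccccc2C=O)c1OC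
F2 | step 7 | [3-(benzyloxy)-4,5-dimethoxyphenyl]methanol | OCc1cc(OC)c(OC)c(OCc2ccccc2)c1
F3 | step 7 | 1-(benzyloxy)-5-(bromomethyl)-2,3-dimethoxybenzene | BrCc1cc(OC)c(OC)c(OCc2ccccc2)c1
F4 | step 7 | [3-(benzyloxy)-4,5-dimethoxybenzyl]triphenylphosphonium bromide | [Br-].COc1cc(C[P+](c2ccccc2)(c2ccccc2)c2ccccc2)cc(OCc2ccccc2)c1OC
F5 | step 7 | 1-(benzyloxy)-5-[2-(2-{6-[2-(4-bromophenyl)ethyl]-2,3-dimethoxyphenoxy}phenyl)ethenyl]-2,3-dimethoxybenzene (E/Z mixture) | COc1ccc(CCc2ccc(Br)cc2)c(Oc2ccccc2C=Cc2cc(OC)c(OC)c(OCc3ccccc3)c2)c1OC
F6 | step 11 | 5-{2-[2-(2,3-dimethoxy-6-{2-[4-(4,4,5,5-tetramethyl-1,3,2-dioxaborolan-2-yl)phenyl]ethyl}phenoxy)phenyl]ethyl}-2,3-dimethoxyphenol | COc1ccc(CCc2ccc(cc2)B2OC(C)(C)C(C)(C)O2)c(Oc2ccccc2CCc2cc(OC)c(OC)c(O)c2)c1OC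
F7 | step 8 | 2-[3-(benzyloxy)-4,5-dimethoxyphenyl]-1-(2-{6-[2-(4-bromophenyl)ethyl]-2,3-dimethoxyphenoxy}phenyl)-2-oxoethyl acetate (racemic) | COc1ccc(CCc2ccc(Br)cc2)c(Oc2ccccc2C(OC(C)=O)C(=O)c2cc(OC)c(OC)c(OCc3ccccc3)c2)c1OC
F8 | step 9 | 1-(benzyloxy)-5-[1-hydrazinylidene-2-(2-{6-[2-(4-bromophenyl)ethyl]-2,3-dimethoxyphenoxy}phenyl)ethyl]-2,3-dimethoxybenzene | COc1ccc(CCc2ccc(Br)cc2)c(Oc2ccccc2CC(=NN)c2cc(OC)c(OC)c(OCc3ccccc3)c2)c1OC
F9 | step 6 | 1-[3-(benzyloxy)-4,5-dimethoxyphenyl]-2-diazoethanone | [N-]=[N+]=CC(=O)c1cc(OC)c(OC)c(OCc2ccccc2)c1
A1 | alternative 1 | tetra-O-methyl ether of the target macrocycle (identical with 19) | COc1cc2cc(c1OC)Oc1ccc(cc1)CCc1ccc(OC)c(OC)c1Oc1ccccc1CC2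
A2 | alternative 1 | 1-(4-bromophenoxy)-5-{2-[2-(6-ethenyl-2,3-dimethoxyphenoxy)phenyl]ethyl}-2,3-dimethoxybenzene | C=Cc1ccc(OC)c(OC)c1Oc1ccccc1CCc1cc(OC)c(OC)c(Oc2ccc(Br)cc2)c1
A3 | alternative 2 | 5-[2-(2-{6-[2-(4-bromophenyl)ethyl]-2,3-dimethoxyphenoxy}phenyl)ethyl]-2,3-di-tert-butoxyphenol | Oc1cc(CCc2ccccc2Oc2c(CCc3ccc(Br)cc3)ccc(OC)c2OC)cc(OC(C)(C)C)c1OC(C)(C)C
A4 | alternative 2 | 5-(2-{6-[2-(4-bromophenyl)ethyl]-2,3-dimethoxyphenoxy}phenyl)-1-diazo-3-methylidenepentan-2-one | C=C(CCc1ccccc1Oc1c(CCc2ccc(Br)cc2)ccc(OC)c1OC)C(=O)C=[N+]=[N-]
A5 | alternative 2 | di-tert-butoxyethyne | CC(C)(C)OC#COC(C)(C)C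
A6 | alternative 3 | macrocyclic phenol with exocyclic methylene on the ring D/ring A bridge (ring A 3-methoxy-4-hydroxy) | C=C1Cc2cc(OC)c(O)c(c2)Oc2ccc(cc2)CCc2ccc(OC)c(OC)c2Oc2ccccc21
A7 | alternative 3 | macrocyclic 2-arylallyl ether of the central ring A oxygen | C=C1COc2c(OC)cccc2Oc2ccc(cc2)CCc2ccc(OC)c(OC)c2Oc2ccccc12
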